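Everything rests on cutting ring A of the isocoumarin into a diene and an alkyne. The feature exploited is its substitution pattern: C8 (aryl ether), C7 (H), C6 (oxygen) and C5 (H) are C6, C5, C4 and C3 of a 6-aryloxy-4-methoxy-2-pyranone, and the carbon-bearing pair C8a/C4a is the ester-conjugated triple bond of methyl deca-2,4-diynoate. One Diels–Alder reaction with loss of CO2 forms C8–C8a and C5–C4a and delivers ring A aromatic, with ether, ester and heptynyl group in place. The precursor is the ring B phenol (from olivetolic acid, its acid masked as a benzyl ester) bound through oxygen to pyranone C6. Lactonisation onto the alkyne (ring C) and one BBr3 treatment finish the synthesis.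

Key step: step 9

Assumption: olivetolic acid is bought as such. The ring B acid is carried as a benzyl ester, because a methyl ester flanked by two ortho substituents would be hard to remove at the end without decarboxylation.
Remark: isocoumarin numbering (C1 to C8a) is used for rings C and A, and ring B is the benzoate ring. In the cycloaddition product 21 the ester sits on the ring A carbon between the ether carbon and the alkynyl carbon. Adduct 20 is the only chiral compound of the main route; it forms as a racemate and both stereocentres vanish on aromatisation.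

Step 1
Reactants: 1 olivetolic acid (2,4-dihydroxy-6-pentylbenzoic acid)
Product: 3 benzyl 2,4-dimethoxy-6-pentylbenzoate, via benzyl olivetolate 2 (not isolated)
Conditions: BnBr (1.05 equiv), KHCO3, DMF, rt; then MeI (excess), K2CO3, 50 °C
Reagents that add atoms: benzyl bromide BrCc1ccccc1; iodomethane CI
Why: Hydrogencarbonate ionises only the carboxylic acid, which is benzylated by SN2, and carbonate/MeI then carries out a Williamson O-methylation of both phenols, the chelated ortho one included.

Step 2
Reactants: 3 benzyl 2,4-dimethoxy-6-pentylbenzoate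
Product: 4 benzyl 3-formyl-4,6-dimethoxy-2-pentylbenzoate
Conditions: Cl2CHOMe, TiCl4, CH2Cl2, –78 → 0 °C; then H2O
Reagents that add atoms: dichloromethyl methyl ether COC(Cl)Cl; water O
Why: Rieche formylation is an electrophilic aromatic substitution that should go to the ring carbon para to one methoxy group and ortho to the other (next to the pentyl chain) and not to the more crowded carbon between the two methoxy groups, as halogenation and formylation of 3,5-dimethoxyalkylbenzenes do.

Step 3
Reactants: 4 benzyl 3-formyl-4,6-dimethoxy-2-pentylbenzoate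
Product: 6 benzyl 3-hydroxy-4,6-dimethoxy-2-pentylbenzoate, via aryl formate 5 (not isolated)
Conditions: mCPBA, CH2Cl2, 0 °C → rt; then MeOH, Et3N (cat.), rt
Reagents that add atoms: mCPBA O=C(OO)c1cccc(Cl)c1
Why: In this Baeyer–Villiger (Dakin-type) oxidation the electron-rich aryl group migrates in the Criegee adduct to give the formate, which mild methanolysis cleaves while the hindered benzyl ester stays.

Step 4
Reactants: 7 malonyl dichloride (two molecules)
Product: 10 6-chloro-4-hydroxy-2H-pyran-2-one, via pyranone acid chloride 8 (not isolated), via pyranone carboxylic acid 9 (not isolated)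
Conditions: neat, rt, 4–5 d (HCl vented); then H2O, 1,4-dioxane, 60 °C
Reagents that add atoms: malonyl dichloride (second molecule of 7) O=C(Cl)CC(Cl)=O; water O
Why: Two molecules of malonyl dichloride self-condense (C-acylation of the enol of one by the other, then O-acylative ring closure with loss of two HCl) to the 3-chlorocarbonyl pyranone 8, water then hydrolyses the acid chloride far faster than the donor-deactivated ring chloride, and the resulting β-keto-acid-type 3-carboxylic acid 9 decarboxylates on warming.

Step 5
Reactants: 10 6-chloro-4-hydroxy-2H-pyran-2-one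
Product: 11 6-chloro-4-methoxy-2H-pyran-2-one
Conditions: TMSCHN2, MeOH–CH2Cl2, 0 °C
Reagents that add atoms: (trimethylsilyl)diazomethane C[Si](C)(C)C=[N+]=[N-]
Why: O-Methylation of the acidic vinylogous acid by a diazoalkane, which 4-hydroxy-2-pyranones undergo mainly at the 4-oxygen, runs without any base that could displace the ring chloride.

Step 6
Reactants: 6 benzyl 3-hydroxy-4,6-dimethoxy-2-pentylbenzoate and 11 6-chloro-4-methoxy-2H-pyran-2-one
Product: 12 benzyl 4,6-dimethoxy-3-[(4-methoxy-2-oxo-2H-pyran-6-yl)oxy]-2-pentylbenzoate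
Conditions: K2CO3, MeCN, rt
Reagents that add atoms: none
Why: Addition–elimination (nucleophilic vinylic substitution) at pyranone C6, a vinylogous acid chloride, lets the hindered phenoxide add to an unhindered sp2 carbon to give a dienolate held by the lactone carbonyl, from which chloride leaves, so no aromatic carbon has to be attacked.

Step 7
Reactants: 13 1,4-dichlorobut-2-yne and 14 1-bromopentane
Product: 16 nona-1,3-diyne, via sodium butadiynide 15 (not isolated)
Conditions: NaNH2 (3 equiv), NH3 (l), –40 °C; then n-C5H11Br, –33 °C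
Reagents that add atoms: none
Why: Twofold dehydrochlorination to buta-1,3-diyne and deprotonation give the monosodium diynide, which is alkylated by SN2 at its terminal carbon, the classical liquid-ammonia route to alka-1,3-diynes.

Step 8
Reactants: 16 nona-1,3-diyne and 17 methyl chloroformate
Product: 19 methyl deca-2,4-diynoate, via lithium nonadiynide 18 (not isolated)
Conditions: n-BuLi, THF, –78 °C; then ClCO2Me, –78 → 0 °C
Reagents that add atoms: none
Why: Deprotonation of the terminal alkyne and C-acylation of the lithium acetylide by the chloroformate is the standard preparation of alk-2-ynoates.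

Step 9
Reactants: 12 benzyl 4,6-dimethoxy-3-[(4-methoxy-2-oxo-2H-pyran-6-yl)oxy]-2-pentylbenzoate and 19 methyl deca-2,4-diynoate
Product: 21 benzyl 3-[3-(hept-1-yn-1-yl)-5-methoxy-2-(methoxycarbonyl)phenoxy]-4,6-dimethoxy-2-pentylbenzoate, via bridged lactone adduct 20 (not isolated)
Conditions: 19 (3 equiv), BHT (cat.), toluene, 150 °C, sealed tube
Reagents that add atoms: none
Why: In a thermal normal-demand [4+2] cycloaddition the pyranone diene (C3=C4–C5=C6), raised in energy by the 4-methoxy and 6-aryloxy donors, adds across the ester-bearing triple bond of 19 to give the 2-oxabicyclo[2.2.2]octadienone 20, which expels CO2 in a retro-[4+2] at the same temperature. The closest known reaction type is the Diels–Alder reaction of 4-methoxy- and 6-alkoxy-2-pyranones with alkynoates, which ends in benzoates after decarboxylation. Ring A is closed by an intermolecular cycloaddition that forms C8–C8a and C5–C4a in one event, and because the lactone bridge is the only fragment that can leave, aromatisation keeps the aryloxy group. The two bridgehead stereocentres of 20 are erased on aromatisation, so no stereocontrol is needed. Orientation should be secured because pyranone C3, the β-carbon of the enol ether with the largest HOMO coefficient, pairs with the β-carbon of the ynoate, which has the largest LUMO coefficient, and this places the aryloxy-bearing carbon next to the ester carbon; site selectivity should follow because only the C2≡C3 bond of 19 is directly conjugated with the ester, while the C4≡C5 bond carries the electron-releasing pentyl group.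

Step 10
Reactants: 21 benzyl 3-[3-(hept-1-yn-1-yl)-5-methoxy-2-(methoxycarbonyl)phenoxy]-4,6-dimethoxy-2-pentylbenzoate
Product: 22 benzyl 4,6-dimethoxy-3-[(6-methoxy-1-oxo-3-pentyl-1H-isochromen-8-yl)oxy]-2-pentylbenzoate
Conditions: Cu(OTf)2 (10 mol %), CF3CO2H, ClCH2CH2Cl, 80 °C
Reagents that add atoms: none
Why: In this acid-promoted 6-endo-dig cyclisation of an ortho-alkynyl benzoate the ester carbonyl oxygen, made electron-rich by the para methoxy and ortho aryloxy groups, attacks the activated alkyne at its pentyl-bearing carbon, C4 is protonated, and trifluoroacetate removes the O-methyl group from the oxonium ion, while the benzyl ester is not ionised by an acid of this strength.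

Step 11
Reactants: 22 benzyl 4,6-dimethoxy-3-[(6-methoxy-1-oxo-3-pentyl-1H-isochromen-8-yl)oxy]-2-pentylbenzoate
Product: 23 4,6-dihydroxy-3-[(6-hydroxy-1-oxo-3-pentyl-1H-isochromen-8-yl)oxy]-2-pentylbenzoic acid (CNP0439913.0)
Conditions: BBr3 (10 equiv), CH2Cl2, –78 °C → rt; then ice–water
Reagents that add atoms: none
Why: In this Lewis-acid ether and ester cleavage BBr3 binds each ether and ester oxygen and bromide removes the alkyl group by attack at carbon (three O–CH3 bonds and the O–CH2Ph bond), so the hindered acyl carbon of ring B, the lactone and the diaryl ether, none of which has a cleavable alkyl–oxygen bond, stay intact.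

Compound list
1 | olivetolic acid (2,4-dihydroxy-6-pentylbenzoic acid) | CCCCCc1cc(O)cc(O)c1C(=O)O | starting material
2 | benzyl 2,4-dihydroxy-6-pentylbenzoate (benzyl olivetolate) | CCCCCc1cc(O)cc(O)c1C(=O)OCc1ccccc1 | intermediate
3 | benzyl 2,4-dimethoxy-6-pentylbenzoate | CCCCCc1cc(OC)cc(OC)c1C(=O)OCc1ccccc1 | intermediate
4 | benzyl 3-formyl-4,6-dimethoxy-2-pentylbenzoate | CCCCCc1c(C=O)c(OC)cc(OC)c1C(=O)OCc1ccccc1 | intermediate
5 | benzyl 3-(formyloxy)-4,6-dimethoxy-2-pentylbenzoate | CCCCCc1c(OC=O)c(OC)cc(OC)c1C(=O)OCc1ccccc1 | intermediate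
6 | benzyl 3-hydroxy-4,6-dimethoxy-2-pentylbenzoate | CCCCCc1c(O)c(OC)cc(OC)c1C(=O)OCc1ccccc1 | intermediate
7 | malonyl dichloride | O=C(Cl)CC(Cl)=O | starting material
8 | 6-chloro-4-hydroxy-2-oxo-2H-pyran-3-carbonyl chloride | O=C(Cl)c1c(O)cc(Cl)oc1=O | intermediate
9 | 6-chloro-4-hydroxy-2-oxo-2H-pyran-3-carboxylic acid | O=C(O)c1c(O)cc(Cl)oc1=O | intermediate
10 | 6-chloro-4-hydroxy-2H-pyran-2-one | Oc1cc(Cl)oc(=O)c1 | intermediate
11 | 6-chloro-4-methoxy-2H-pyran-2-one | COc1cc(Cl)oc(=O)c1 | intermediate
12 | benzyl 4,6-dimethoxy-3-[(4-methoxy-2-oxo-2H-pyran-6-yl)oxy]-2-pentylbenzoate | COc1cc(=O)oc(Oc2c(OC)cc(OC)c(C(=O)OCc3ccccc3)c2CCCCC)c1 | intermediate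
13 | 1,4-dichlorobut-2-yne | ClCC#CCCl | starting material
14 | 1-bromopentane | CCCCCBr | starting material
15 | sodium buta-1,3-diyn-1-ide | [Na+].[C-]#CC#C | intermediate
16 | nona-1,3-diyne | CCCCCC#CC#C | intermediate
17 | methyl chloroformate | COC(=O)Cl | starting material
18 | lithium nona-1,3-diyn-1-ide | [Li+].[C-]#CC#CCCCCC | intermediate
19 | methyl deca-2,4-diynoate | CCCCCC#CC#CC(=O)OC | intermediate
20 | methyl 1-{3-[(benzyloxy)carbonyl]-4,6-dimethoxy-2-pentylphenoxy}-5-(hept-1-yn-1-yl)-8-methoxy-3-oxo-2-oxabicyclo[2.2.2]octa-5,7-diene-6-carboxylate (racemic) | COC(=O)C1=C(C#CCCCCC)C2C(=O)OC1(Oc3c(OC)cc(OC)c(C(=O)OCc4ccccc4)c3CCCCC)C=C2OC | intermediate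
21 | benzyl 3-[3-(hept-1-yn-1-yl)-5-methoxy-2-(methoxycarbonyl)phenoxy]-4,6-dimethoxy-2-pentylbenzoate | CCCCCC#Cc1cc(OC)cc(Oc2c(OC)cc(OC)c(C(=O)OCc3ccccc3)c2CCCCC)c1C(=O)OC | intermediate
22 | benzyl 4,6-dimethoxy-3-[(6-methoxy-1-oxo-3-pentyl-1H-isochromen-8-yl)oxy]-2-pentylbenzoate | CCCCCc1cc2cc(OC)cc(Oc3c(OC)cc(OC)c(C(=O)OCc4ccccc4)c3CCCCC)c2c(=O)o1 | intermediate
23 | 4,6-dihydroxy-3-[(6-hydroxy-1-oxo-3-pentyl-1H-isochromen-8-yl)oxy]-2-pentylbenzoic acid | CCCCCc1cc2cc(O)cc(Oc3c(O)cc(O)c(C(=O)O)c3CCCCC)c2c(=O)o1 | target

Total step count: 11. Longest linear sequence: 7 steps (steps 1, 2, 3, 6, 9, 10, 11).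

Steps most likely to fail

Step 9. The cycloaddition may take place at the remote triple bond or in the reversed orientation, or the pyranone may decay thermally before the mono-activated alkyne reacts. The fallback sets out from 12 and comes back at 21. Compound 12 would be heated with methyl 3-bromoprop-2-ynoate F1 (from methyl propiolate, NBS and catalytic AgNO3 in acetone), a dienophile with a single, more electron-poor triple bond, so that no choice of site exists and the ester alone dictates orientation. The bridged bromo lactone adduct F2 would lose CO2 to give benzyl 3-[3-bromo-5-methoxy-2-(methoxycarbonyl)phenoxy]-4,6-dimethoxy-2-pentylbenzoate F3. Sonogashira coupling of F3 with 1-heptyne (Pd(PPh3)2Cl2, CuI, Et3N, THF, 50 °C) would then give 21.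

Step 6. The hindered phenoxide may attack the lactone carbonyl and open the ring instead of substituting at C6, or the substitution may be too slow to compete with decay of the chloropyranone in base. The fallback sets out from 6 and comes back at 12; it builds the pyranone on the aryl oxygen instead of substituting a finished ring. Compound 6 would be acetylated (Ac2O, pyridine, DMAP) to benzyl 3-acetoxy-4,6-dimethoxy-2-pentylbenzoate F4. F4 would be converted with LiN(i-Pr)2 and TMSCl (THF, –78 °C) into the ketene silyl acetal benzyl 4,6-dimethoxy-2-pentyl-3-({1-[(trimethylsilyl)oxy]ethenyl}oxy)benzoate F5. Annulation of F5 with malonyl dichloride 7 (CH2Cl2, –78 °C → rt), in the manner of the silyl enol ether–malonyl dichloride synthesis of 4-hydroxy-2-pyranones, would give benzyl 3-[(4-hydroxy-2-oxo-2H-pyran-6-yl)oxy]-4,6-dimethoxy-2-pentylbenzoate F6. O-Methylation of F6 with TMSCHN2 as in step 5 would give 12.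

Step 11. The benzyl group set free under the Lewis acid may re-attack the electron-rich rings, ether cleavage may stop short at the non-chelated 6-methoxy group, or the liberated dihydroxybenzoic acid may decarboxylate during the acidic quench. The fallback sets out from 22 and comes back at 23; it separates ester removal from ether cleavage. The benzyl ester would first be taken off by hydrogenolysis (H2, 1 atm, Pd/C, EtOAc, rt, short contact to spare the C3=C4 bond) to give 4,6-dimethoxy-3-[(6-methoxy-1-oxo-3-pentyl-1H-isochromen-8-yl)oxy]-2-pentylbenzoic acid F7. The three methyl ethers of F7 would then be cleaved with BBr3 (CH2Cl2, –78 → 0 °C, cold quench) to give 23, with no benzyl electrophile present.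

Further compounds
F1 | step 9 | methyl 3-bromoprop-2-ynoate | COC(=O)C#CBr
F2 | step 9 | methyl 1-{3-[(benzyloxy)carbonyl]-4,6-dimethoxy-2-pentylphenoxy}-5-bromo-8-methoxy-3-oxo-2-oxabicyclo[2.2.2]octa-5,7-diene-6-carboxylate (racemic) | COC(=O)C1=C(Br)C2C(=O)OC1(Oc3c(OC)cc(OC)c(C(=O)OCc4ccccc4)c3CCCCC)C=C2OC
F3 | step 9 | benzyl 3-[3-bromo-5-methoxy-2-(methoxycarbonyl)phenoxy]-4,6-dimethoxy-2-pentylbenzoate | COC(=O)c1c(Br)cc(OC)cc1Oc1c(OC)cc(OC)c(C(=O)OCc2ccccc2)c1CCCCC
F4 | step 6 | benzyl 3-acetoxy-4,6-dimethoxy-2-pentylbenzoate | CCCCCc1c(OC(C)=O)c(OC)cc(OC)c1C(=O)OCc1ccccc1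
F5 | step 6 | benzyl 4,6-dimethoxy-2-pentyl-3-({1-[(trimethylsilyl)oxy]ethenyl}oxy)benzoate | CCCCCc1c(OC(=C)O[Si](C)(C)C)c(OC)cc(OC)c1C(=O)OCc1ccccc1
F6 | step 6 | benzyl 3-[(4-hydroxy-2-oxo-2H-pyran-6-yl)oxy]-4,6-dimethoxy-2-pentylbenzoate | CCCCCc1c(Oc2cc(O)cc(=O)o2)c(OC)cc(OC)c1C(=O)OCc1ccccc1
F7 | step 11 | 4,6-dimethoxy-3-[(6-methoxy-1-oxo-3-pentyl-1H-isochromen-8-yl)oxy]-2-pentylbenzoic acid | CCCCCc1cc2cc(OC)cc(Oc3c(OC)cc(OC)c(C(=O)O)c3CCCCC)c2c(=O)o1
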